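## Structural features

The target 23 is a 3,3'-biflavanone: two chroman-4-one units (rings A/C and A'/C'), each with a 4-methoxyphenyl ring B on C2, joined by one single bond between the sp3 carbons C3 and C3'. The four stereocentres C2, C3, C3' and C2' stand in a row and are all R, so each pyranone ring is 2,3-cis (aryl group and C3–C3' bond on the same face) and the stereochemical core is C2-symmetric. The constitution is not symmetric: ring A has free hydroxyls at C5 and C7, ring A' a hydroxyl at C5' and a methyl ether at C7', so the two 7-oxygens must be told apart. The fragile elements are the C3–H and C3'–H bonds alpha to the ketones (the cis arrangement is the less stable one and epimerises through the enol), the O1–C2 bonds (opened to the chalcone by base, benzylic to an anisyl ring in acid) and the electron-rich rings A. The real difficulty is the C3–C3' bond between two crowded tertiary carbons, combined with cis rings in one enantiomer that must never meet base once the ketones exist. The key step exploits that C3 and C3' are adjacent, each inside a six-membered ring O1–C2–C3–C4–C4a–C8a and each next to C4: they can be the two carbons of an alkyne whose propargylic carbons are C2 and C2', and the C3–C4 and C3'–C4' bonds can be made as ring alkenes from vinyl groups on C4a and C4a'.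

## Logic of the disconnections

23 to 22. Cut: the three benzyl–oxygen bonds on O5, O7 and O5'. Reason: hydrogenolysis is the one deprotection that needs neither acid nor base. Gain: every earlier intermediate is a neutral ether, and because O7' is a methyl ether from the start, no late differentiation of the two 7-oxygens is needed. Demand: aryl benzyl ethers must go without opening the cyclic benzylic C2–O1 bonds or reducing C4=O.

22 to 21. Cut: the two C4=O pi bonds, back to secondary alcohols. Reason: the ketone is what makes C3–H labile, so it is introduced as late as possible. Gain: no earlier intermediate can epimerise at C3 or C3'. Demand: a non-basic oxidant that leaves rings A alone.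

21 to 19. Cut: C3–H, C4–O, C3'–H and C4'–O (retro-hydroboration–oxidation). Reason: both C3 carbons become sp2 carbons of a conjugated diene. Gain: four of six stereocentres disappear; only C2 and C2' remain. Demand: boron on C4 and C4', and addition from the face opposite each 2-aryl group, twice.

19 to 18 (key disconnection). Cut: the ring bonds C3=C4 and C3'=C4'; the C3–C3' single bond reverts to a triple bond and each C4 regains a terminal methylene. Reason: the most crowded bond of 23 is then never formed between two sp3 carbons; it is present from the start as an alkyne. Gain: both pyran rings open and the problem becomes an acyclic bis(aryl ether) of a butynediol with two stereocentres. Demand: a cascade that starts at a styrene, passes the alkyne in the exo mode and ends on the second styrene, leaving C2 and C2' untouched.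

18 to 17. Cut: the C4'=CH2 double bond, back to a formyl group. Reason: the formyl group is needed one step earlier as activator of the aryl fluoride. Gain: the styrene is traced to a stable aldehyde. Demand: methylenation of a 2,6-dioxygenated benzaldehyde without removing the propargylic C–H.

17 to 16 and 9. Cut: O1'–C8a'. Reason: forming this bond at the arene leaves the C2'–O bond intact, so the configuration is carried over. Gain: ring A' with its methyl ether becomes a small separate aldehyde. Demand: the alkoxide must displace fluoride faster than it transfers hydride to the formyl group.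

16 to 15 and 10. Cut: C2'–C3', a C(sp3)–C(sp) bond. Reason: this is where the two halves become different; ring A is already attached on one side when the second carbinol is made, so no diol has to be desymmetrised. Gain: half of the carbon skeleton comes from a commodity aldehyde. Demand: catalyst-controlled Re-face alkynylation with the alkyne as limiting partner.

15 to 14. Cut: C(sp)–H back to C(sp)–Si. Reason: the silyl group protects the alkyne terminus through two basic steps. Gain: none in skeleton, only in safety. Demand: removal without isomerising the propargylic ether.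

14 to 13. Cut: C4=CH2 back to formyl, for the same reason and with the same demand as for 18.

13 to 12 and 4. Cut: O1–C8a. Reason and demand as for 17. Gain: ring A becomes aldehyde 4 and the chiral part shrinks to a simple propargylic alcohol.

12 to 10 and 11. Cut: C2–C3. Reason: one catalytic asymmetric alkynylation sets C2. Gain: the C3/C3' two-carbon unit and ring B come from two purchasable compounds. Demand: Re-face selectivity on an electron-rich aryl aldehyde.

4 to 2. Cut: the aryl–CHO bond. Reason: electrophilic formylation of a dialkoxyfluoroarene is direct. Gain: a symmetric arene. Demand: formylation between fluorine and one ether, not between the two ethers.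

2 to 1. Cut: two benzyl–oxygen bonds. Gain: a purchasable fluorinated diphenol. Demand: none beyond complete dialkylation.

9 to 8. Cut: one benzyl–oxygen bond. Reason: the ortho oxygen must be neutral for SNAr and removable at the end. Demand: O-alkylation of a hydrogen-bonded phenol.

8 to 7. Cut: O–H back to O–CH3 ortho to the formyl group. Reason: the two oxygens of ring A' are distinguished by chelation, not statistically. Gain: a symmetric dimethyl ether. Demand: cleavage of only the chelated methyl ether.

7 to 5. Cut: the aryl–CHO bond, as for 4. Gain: a purchasable arene.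

## Other disconnections considered

Alternative 1: The cut goes through C3–C3' and, formally, both O1–C2 bonds: 23 is traced to the dilactone A2, and A2 to two molecules of (E)-4-methoxycinnamic acid A1. Forward, A1 is oxidised by one electron (Tl(OCOCF3)3 with BF3·OEt2, trivalent thallium as oxidant, or an anode); two radical cations join at the carbons alpha to the carboxyl groups and each carboxyl oxygen closes on the benzylic cation of the other half.
- In its favour: one step from a commodity acid makes C3–C3' and fixes the relative configuration of all four stereocentres. The exo,exo cis-fused bicycle A2 corresponds centre for centre to the cis,cis arrangement of 23. On this point, and in steps to a stereodefined core, the alternative is better than the chosen plan.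
- Equal: neither plan has to join two sp3 carbons to obtain C3–C3'. Here the bond is made between two alkene carbons; in the chosen plan it is the acetylene unit itself.
- Against: nothing in a radical-cation dimerisation controls absolute configuration, so A2 would be racemic and need resolution, whereas the chosen plan sets C2 and C2' by catalysis.
- Against: the lactones are crossed; the acyl carbon on C3 is bound to the oxygen on C2'. Both acyl–oxygen bonds would have to be broken, each acyl carbon would have to acylate a ring A, and each benzylic oxygen would then have to be arylated by the ring A of its own half with retention. The opened intermediates are beta-aryl-beta-hydroxy carbonyl compounds prone to retro-aldol cleavage, dehydration and relactonisation, and two different rings A would have to be placed on a symmetric bis-electrophile.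
- Comparison: an open-shell coupling controlled by the substrate alone against a closed-shell, tether-controlled metathesis; shorter on paper up to A2, longer and far less predictable from A2 to 23.

Alternative 2: The cut goes through O1–C8a and C4–C4a of both halves: 23 is traced to the bis(2'-hydroxychalcone) A5, and A5 to the diacid A3 and two equivalents of the aryne precursor A4. Forward, CsF releases the aryne from A4; a carboxylate oxygen of A3 adds to the aryne carbon remote from the neighbouring benzyloxy group, the aryl anion attacks the carboxyl carbon, and the four-membered intermediate opens to the ortho-hydroxyaryl ketone, twice.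
- In its favour: highly convergent; both rings A are attached in one operation with the orientation dictated by the polarisation of the aryne, and A3 should be available in very few steps by a twofold Stobbe-type condensation with 10. Up to its key step the alternative is better in step count.
- Equal: C3–C3' poses no problem, since it is present in A3 from the start.
- Against: the key step closes no ring and sets no stereocentre. All four would have to arise in a later double oxa-Michael closure of A5, where C3 is set by protonation of an enol(ate); equilibration leads to 2,3-trans rings, and cis,cis in one enantiomer would need kinetic protonation and enantiocontrol in two consecutive closures.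
- Against: A5 is symmetric, so the 7'-methyl ether would have to be introduced statistically. The aryne step competes with simple O-arylation to the aryl ester and with ene reactions of the diene, and dienes of the A3 type isomerise and electrocyclise in light.
- Comparison: the chosen plan draws its stereocontrol from two preset centres and a tether; the alternative is shorter but leaves all stereocontrol to its least controllable step.

Alternative 3: The cut goes through the two C2–aryl bonds: 23 is traced to A8, and A8 to the unsymmetrical 3,3'-bichromone A6 and two equivalents of 4-methoxyphenylboronic acid A7. Forward, an arylpalladium species from A7 and Pd(OCOCF3)2 (divalent palladium) with a chiral pyridine–oxazoline ligand adds across C2=C3 and then C2'=C3', and the palladium enolates are protonated.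
- Equal: absolute configuration at C2 and C2' comes from a catalyst, and the two rings A are already different in A6.
- Better: rings B arrive last, which suits analogue synthesis, and only deprotection follows the key step.
- Against: a 3-substituted chromone is a trisubstituted, donor-deactivated acceptor with a crowded beta carbon, and the second addition takes place next to the first adduct; conversion is doubtful.
- Against: C3 and C3' are set by enolate protonation, not by the catalyst, which is expected to give the more stable 2,3-trans rings, whereas 23 is cis,cis. The chosen plan sets these centres by a syn addition whose facial sense is dictated by C2.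
- Against: unit 2 of A8 must lose its 5'-methyl group under Lewis acid on an epimerisable cis ketone; the chosen plan ends with neutral hydrogenolysis.
- Comparison: both plans use catalyst control for C2, but only the chosen plan has a stereospecific event for C3.

Key step: step 13

Remark on configuration: 23 is (2R,2'R,3R,3'R). C2 and C2' carry the descriptor S in 12, 13, 14, 16, 17, 18 and 19 and the descriptor R in 15, 21, 22 and 23 only because the CIP rank of the 4-methoxyphenyl group against the neighbouring carbon changes (the silylated or disubstituted alkyne carbon and the diene carbon rank above the aryl group, the ethynyl carbon and the sp3 carbon C3 below it); the spatial arrangement is the same from 12 to 23.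

Remark on the design: a C2-symmetric tetrabenzyl dienyne would end in a tetraphenol with two equivalent 7-hydroxyls, so the 7'-methyl ether could only be introduced statistically and under conditions that endanger the cis ketones. Dienyne 18 therefore carries the 7'-OMe from the start, and its carbinol centres are set one at a time by alkynylation rather than by reducing a diaryl ynedione, in which aryl and alkynyl compete as directing groups. The bonds formed and rings closed in the key step are unchanged.

Assumption: (R,R)-ProPhenol, 2,6-bis{[(R)-2-(hydroxydiphenylmethyl)pyrrolidin-1-yl]methyl}-4-methylphenol, is taken to be the antipode that adds the alkynyl group to the Re face of 10; the mirror-image ligand is used in steps 6 and 10 if the check on 12 shows otherwise.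

## Route

Step 1
Reactants: 1 5-fluororesorcinol
Product: 2 1,3-bis(benzyloxy)-5-fluorobenzene
Conditions: BnBr, K2CO3, DMF, 60 °C
Reagents that add atoms: benzyl bromide, BrCc1ccccc1
Why: Williamson etherification of both phenols with K2CO3 as base. Benzyl ethers tolerate alkoxide, ylide, organozinc, ruthenium carbene, borane and periodinane chemistry and leave by neutral hydrogenolysis in the last step.

Step 2
Reactants: 2 1,3-bis(benzyloxy)-5-fluorobenzene
Product: 4 2,4-bis(benzyloxy)-6-fluorobenzaldehyde, via iminium chloride 3 (not isolated)
Conditions: POCl3, DMF, 0 → 70 °C; then aq NaOAc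
Reagents that add atoms: N,N-dimethylformamide, CN(C)C=O; water, O
Why: Vilsmeier–Haack formylation through iminium salt 3, hydrolysed on work-up. The position between fluorine and one benzyloxy group is para to the other benzyloxy group and less crowded than the position between the two ethers, so the 6-fluoro aldehyde should be the main regioisomer and is purified by crystallisation. Fluorine ortho to the formyl group is the leaving group for the later SNAr.

Step 3
Reactants: 5 1-fluoro-3,5-dimethoxybenzene
Product: 7 2-fluoro-4,6-dimethoxybenzaldehyde, via iminium chloride 6 (not isolated)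
Conditions: POCl3, DMF, 0 → 70 °C; then aq NaOAc
Reagents that add atoms: N,N-dimethylformamide, CN(C)C=O; water, O
Why: Vilsmeier–Haack formylation through iminium salt 6, with the same regiochemical preference as in step 2 (para to one methoxy group, ortho to fluorine).

Step 4
Reactants: 7 2-fluoro-4,6-dimethoxybenzaldehyde
Product: 8 2-fluoro-6-hydroxy-4-methoxybenzaldehyde
Conditions: BCl3, CH2Cl2, −78 → 0 °C; then H2O
Reagents that add atoms: none
Why: Chelation-controlled aryl methyl ether cleavage: BCl3 binds the formyl oxygen and the ortho methoxy oxygen in a six-membered chelate, so chloride removes only that methyl group. The para methoxy group, which becomes the 7'-OMe of the target, lies outside the chelate and is kept at this temperature.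

Step 5
Reactants: 8 2-fluoro-6-hydroxy-4-methoxybenzaldehyde
Product: 9 2-(benzyloxy)-6-fluoro-4-methoxybenzaldehyde
Conditions: BnBr, K2CO3, DMF, rt
Reagents that add atoms: benzyl bromide, BrCc1ccccc1
Why: Williamson etherification of the hydrogen-bonded phenol. A free phenoxide would shut down the later SNAr, and the benzyl group leaves with the others in the final hydrogenolysis.

Step 6
Reactants: 10 4-methoxybenzaldehyde; 11 ethynyltriisopropylsilane
Product: 12 (S)-1-(4-methoxyphenyl)-3-(triisopropylsilyl)prop-2-yn-1-ol
Conditions: Me2Zn, (R,R)-ProPhenol (10 mol %), Ph3PO (20 mol %), toluene, 0 °C; then aq NH4Cl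
Reagents that add atoms: none
Why: Catalytic enantioselective alkynylation of an aryl aldehyde: Me2Zn and the alkyne give an alkynylzinc species held by the ProPhenol ligand, which adds to the aldehyde bound at the second zinc centre. The carbinol stereocentre (C2 of the target) is set by the ligand, which has to deliver the alkynyl group to the Re face of 10; the sense of induction is checked by Mosher ester analysis at this stage.

Step 7
Reactants: 12 (S)-1-(4-methoxyphenyl)-3-(triisopropylsilyl)prop-2-yn-1-ol; 4 2,4-bis(benzyloxy)-6-fluorobenzaldehyde
Product: 13 2,4-bis(benzyloxy)-6-{[(1S)-1-(4-methoxyphenyl)-3-(triisopropylsilyl)prop-2-yn-1-yl]oxy}benzaldehyde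
Conditions: NaH, THF–DMF, 0 °C; then 4, 0 °C → rt
Reagents that add atoms: none
Why: SNAr (addition–elimination) of the sodium alkoxide at the carbon bearing fluorine, activated by the ortho formyl group; both benzyloxy groups are meta to the reacting carbon and do not donate into it. The carbinol C–O bond is not involved, so the configuration is retained, and the triisopropylsilyl group shields the alkyne terminus from alkoxide and fluoride.

Step 8
Reactants: 13 2,4-bis(benzyloxy)-6-{[(1S)-1-(4-methoxyphenyl)-3-(triisopropylsilyl)prop-2-yn-1-yl]oxy}benzaldehyde
Product: 14 {(3S)-3-[3,5-bis(benzyloxy)-2-vinylphenoxy]-3-(4-methoxyphenyl)prop-1-yn-1-yl}triisopropylsilane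
Conditions: Ph3PCH3Br, KOtBu, THF, 0 °C → rt
Reagents that add atoms: methyltriphenylphosphonium bromide, C[P+](c1ccccc1)(c1ccccc1)c1ccccc1.[Br-]
Why: Wittig methylenation of the hindered, electron-rich aldehyde with the unstabilised ylide, which creates the first styrene (C4 and its methylene partner). The ylide is used in slight excess only and without free KOtBu, so the propargylic C–H is not removed.

Step 9
Reactants: 14 {(3S)-3-[3,5-bis(benzyloxy)-2-vinylphenoxy]-3-(4-methoxyphenyl)prop-1-yn-1-yl}triisopropylsilane
Product: 15 1,5-bis(benzyloxy)-3-{[(1R)-1-(4-methoxyphenyl)prop-2-yn-1-yl]oxy}-2-vinylbenzene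
Conditions: Bu4NF, AcOH, THF, 0 °C → rt
Reagents that add atoms: none
Why: Fluoride-induced cleavage of the C(sp)–Si bond to free the terminal alkyne. Acetic acid buffers the medium so that the propargylic C–H, activated by aryl, aryloxy and alkynyl groups, is not isomerised to the allene.

Step 10
Reactants: 15 1,5-bis(benzyloxy)-3-{[(1R)-1-(4-methoxyphenyl)prop-2-yn-1-yl]oxy}-2-vinylbenzene; 10 4-methoxybenzaldehyde
Product: 16 (1S,4S)-4-[3,5-bis(benzyloxy)-2-vinylphenoxy]-1,4-bis(4-methoxyphenyl)but-2-yn-1-ol
Conditions: Me2Zn, (R,R)-ProPhenol (20 mol %), Ph3PO (40 mol %), toluene, 0 °C; then aq NH4Cl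
Reagents that add atoms: none
Why: Second zinc–ProPhenol alkynylation, with the alkyne as limiting component and the inexpensive aldehyde in excess; the C2'–C3' bond is formed. The new carbinol stereocentre (C2' of the target) is set by the catalyst with the same Re-face sense as in step 6, since the existing centre lies across the linear alkyne and exerts no useful bias; a minor diastereomer is removable by chromatography.

Step 11
Reactants: 16 (1S,4S)-4-[3,5-bis(benzyloxy)-2-vinylphenoxy]-1,4-bis(4-methoxyphenyl)but-2-yn-1-ol; 9 2-(benzyloxy)-6-fluoro-4-methoxybenzaldehyde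
Product: 17 2-(benzyloxy)-6-{[(1S,4S)-4-[3,5-bis(benzyloxy)-2-vinylphenoxy]-1,4-bis(4-methoxyphenyl)but-2-yn-1-yl]oxy}-4-methoxybenzaldehyde
Conditions: NaH, THF–DMF, 0 °C; then 9, 0 °C → rt
Reagents that add atoms: none
Why: SNAr as in step 7, with the fluoroaldehyde that carries the future 7'-OMe; the ortho formyl group activates and the carbinol carbon keeps its configuration.

Step 12
Reactants: 17 2-(benzyloxy)-6-{[(1S,4S)-4-[3,5-bis(benzyloxy)-2-vinylphenoxy]-1,4-bis(4-methoxyphenyl)but-2-yn-1-yl]oxy}-4-methoxybenzaldehyde
Product: 18 1,5-bis(benzyloxy)-3-{[(1S,4S)-4-[3-(benzyloxy)-5-methoxy-2-vinylphenoxy]-1,4-bis(4-methoxyphenyl)but-2-yn-1-yl]oxy}-2-vinylbenzene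
Conditions: Ph3PCH3Br, KOtBu, THF, 0 °C → rt
Reagents that add atoms: methyltriphenylphosphonium bromide, C[P+](c1ccccc1)(c1ccccc1)c1ccccc1.[Br-]
Why: Wittig methylenation as in step 8, giving the second styrene. The bis(trialkoxystyrene) is acid-sensitive and is purified on silica gel deactivated with Et3N.

Step 13
Reactants: 18 1,5-bis(benzyloxy)-3-{[(1S,4S)-4-[3-(benzyloxy)-5-methoxy-2-vinylphenoxy]-1,4-bis(4-methoxyphenyl)but-2-yn-1-yl]oxy}-2-vinylbenzene
Product: 19 (2S,2'S)-5,5',7-tris(benzyloxy)-7'-methoxy-2,2'-bis(4-methoxyphenyl)-2H,2'H-3,3'-bichromene
Conditions: RuCl2(=CHPh)(H2IMes)(PCy3) (10 mol %), CH2Cl2 (0.005 M), 40 °C, Ar, dark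
Reagents that add atoms: none
Why: Tandem ring-closing enyne–alkene metathesis (dienyne metathesis) with the second-generation Grubbs catalyst RuCl2(=CHPh)(H2IMes)(PCy3), the closest known reaction type being the conversion of acyclic dienynes with a central alkyne into two rings joined through the former alkyne carbons. The benzylidene exchanges with one terminal styrene to give a ruthenium arylidene whose carbene carbon is C4. This carbene adds to the triple bond in the exo mode, C4 bonding to the nearer alkyne carbon C3, and the ruthenacyclobutene opens to the first six-membered ring O1–C2–C3=C4–C4a–C8a with a new carbene on C3'. The C3' carbene then undergoes ordinary ring-closing metathesis with the second styrene through a ruthenacyclobutane, closing the second six-membered ring O1'–C2'–C3'=C4'–C4a'–C8a' in the same exo sense, releasing ethylene by way of Ru=CH2 and leaving the old triple bond as the C3–C3' single bond of a conjugated diene. No stereocentre is formed, and C2 and C2' are spectators whose spatial arrangement is carried over unchanged. The step needs the order styrene, alkyne, second styrene and exo rather than endo addition to the alkyne; the substrate secures both, since only the terminal vinyl groups are accessible to the catalyst, the doubly branched internal alkyne is shielded from intermolecular attack, and the four-atom tether C4a–C8a–O1–C2 between C4 and C3 favours the six-membered exo closure over the seven-membered endo one. Because both sides have the same tether, initiation at either styrene leads to the same product. High dilution suppresses cross metathesis, and the mild temperature and exclusion of light guard against oxa-6π opening of the 2H-chromene, which would erode the configuration at C2.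

Step 14
Reactants: 19 (2S,2'S)-5,5',7-tris(benzyloxy)-7'-methoxy-2,2'-bis(4-methoxyphenyl)-2H,2'H-3,3'-bichromene
Product: 21 (2R,2'R,3S,3'S,4S,4'S)-5,5',7-tris(benzyloxy)-7'-methoxy-2,2'-bis(4-methoxyphenyl)-[3,3'-bichromane]-4,4'-diol, via bis(alkylborane) 20 (not isolated)
Conditions: BH3·SMe2, THF, 0 °C → rt; then aq NaOH, H2O2, 0 °C
Reagents that add atoms: hydrogen peroxide, OO
Why: Hydroboration–oxidation of both trisubstituted ring alkenes through bis(alkylborane) 20: boron goes to the unsubstituted, terminal carbons C4 and C4' of the diene, as in the hydroboration of 3-aryl-2H-chromenes to chroman-4-ols, and hydrogen to C3 and C3'. Each 2-aryl group stands pseudoaxial next to the substituted C3 and blocks one face, so H and B add syn from the opposite face; this sets C3 and C3' with H3 cis to H2 (aryl cis to the C3–C3' bond) under control of C2 and C2'. Oxidation of C–B to C–O goes with retention, and the configuration created at C4 and C4' is removed in step 15.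

Step 15
Reactants: 21 (2R,2'R,3S,3'S,4S,4'S)-5,5',7-tris(benzyloxy)-7'-methoxy-2,2'-bis(4-methoxyphenyl)-[3,3'-bichromane]-4,4'-diol
Product: 22 (2R,2'R,3R,3'R)-5,5',7-tris(benzyloxy)-7'-methoxy-2,2'-bis(4-methoxyphenyl)-[3,3'-bichromane]-4,4'-dione
Conditions: Dess–Martin periodinane, NaHCO3, CH2Cl2, 0 °C → rt
Reagents that add atoms: none
Why: Dess–Martin oxidation of the two benzylic secondary alcohols to the ketones. The buffered, non-basic medium and low temperature keep the new alpha stereocentres C3 and C3', which are in the less stable cis arrangement, from epimerising through the enol.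

Step 16
Reactants: 22 (2R,2'R,3R,3'R)-5,5',7-tris(benzyloxy)-7'-methoxy-2,2'-bis(4-methoxyphenyl)-[3,3'-bichromane]-4,4'-dione
Product: 23 (2R,2'R,3R,3'R)-5,5',7-trihydroxy-7'-methoxy-2,2'-bis(4-methoxyphenyl)-[3,3'-bichromane]-4,4'-dione
Conditions: H2 (1 atm), 10% Pd/C, EtOAc–MeOH, rt
Reagents that add atoms: none
Why: Catalytic hydrogenolysis of the three aryl benzyl ethers under neutral conditions; the three methyl ethers stay. No acid or base is present, so neither enolisation at C3 nor ring opening at O1–C2 can scramble the four stereocentres, and the reaction is stopped once the benzyl groups are gone to spare the cyclic benzylic C2–O1 bonds and the ketones.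

## Compound list

1 | 5-fluororesorcinol (5-fluorobenzene-1,3-diol) | Oc1cc(O)cc(F)c1 | starting material
2 | 1,3-bis(benzyloxy)-5-fluorobenzene | Fc1cc(OCc2ccccc2)cc(OCc2ccccc2)c1 | intermediate
3 | [2,4-bis(benzyloxy)-6-fluorobenzylidene]dimethyliminium chloride | C[N+](C)=Cc1c(F)cc(OCc2ccccc2)cc1OCc1ccccc1.[Cl-] | intermediate (not isolated)
4 | 2,4-bis(benzyloxy)-6-fluorobenzaldehyde | O=Cc1c(F)cc(OCc2ccccc2)cc1OCc1ccccc1 | intermediate
5 | 1-fluoro-3,5-dimethoxybenzene | COc1cc(F)cc(OC)c1 | starting material
6 | (2-fluoro-4,6-dimethoxybenzylidene)dimethyliminium chloride | C[N+](C)=Cc1c(F)cc(OC)cc1OC.[Cl-] | intermediate (not isolated)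
7 | 2-fluoro-4,6-dimethoxybenzaldehyde | COc1cc(F)c(C=O)c(OC)c1 | intermediate
8 | 2-fluoro-6-hydroxy-4-methoxybenzaldehyde | COc1cc(O)c(C=O)c(F)c1 | intermediate
9 | 2-(benzyloxy)-6-fluoro-4-methoxybenzaldehyde | COc1cc(F)c(C=O)c(OCc2ccccc2)c1 | intermediate
10 | 4-methoxybenzaldehyde | COc1ccc(C=O)cc1 | starting material
11 | ethynyltriisopropylsilane | C#C[Si](C(C)C)(C(C)C)C(C)C | starting material
12 | (S)-1-(4-methoxyphenyl)-3-(triisopropylsilyl)prop-2-yn-1-ol | COc1ccc([C@@H](C#C[Si](C(C)C)(C(C)C)C(C)C)O)cc1 | intermediate
13 | 2,4-bis(benzyloxy)-6-{[(1S)-1-(4-methoxyphenyl)-3-(triisopropylsilyl)prop-2-yn-1-yl]oxy}benzaldehyde | COc1ccc([C@@H](C#C[Si](C(C)C)(C(C)C)C(C)C)Oc2cc(OCc3ccccc3)cc(OCc3ccccc3)c2C=O)cc1 | intermediate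
14 | {(3S)-3-[3,5-bis(benzyloxy)-2-vinylphenoxy]-3-(4-methoxyphenyl)prop-1-yn-1-yl}triisopropylsilane | COc1ccc([C@@H](C#C[Si](C(C)C)(C(C)C)C(C)C)Oc2cc(OCc3ccccc3)cc(OCc3ccccc3)c2C=C)cc1 | intermediate
15 | 1,5-bis(benzyloxy)-3-{[(1R)-1-(4-methoxyphenyl)prop-2-yn-1-yl]oxy}-2-vinylbenzene | COc1ccc([C@@H](C#C)Oc2cc(OCc3ccccc3)cc(OCc3ccccc3)c2C=C)cc1 | intermediate
16 | (1S,4S)-4-[3,5-bis(benzyloxy)-2-vinylphenoxy]-1,4-bis(4-methoxyphenyl)but-2-yn-1-ol | COc1ccc([C@@H](C#C[C@@H](O)c2ccc(OC)cc2)Oc2cc(OCc3ccccc3)cc(OCc3ccccc3)c2C=C)cc1 | intermediate
17 | 2-(benzyloxy)-6-{[(1S,4S)-4-[3,5-bis(benzyloxy)-2-vinylphenoxy]-1,4-bis(4-methoxyphenyl)but-2-yn-1-yl]oxy}-4-methoxybenzaldehyde | COc1ccc([C@@H](C#C[C@@H](Oc2cc(OC)cc(OCc3ccccc3)c2C=O)c2ccc(OC)cc2)Oc2cc(OCc3ccccc3)cc(OCc3ccccc3)c2C=C)cc1 | intermediate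
18 | 1,5-bis(benzyloxy)-3-{[(1S,4S)-4-[3-(benzyloxy)-5-methoxy-2-vinylphenoxy]-1,4-bis(4-methoxyphenyl)but-2-yn-1-yl]oxy}-2-vinylbenzene | COc1ccc([C@@H](C#C[C@@H](Oc2cc(OC)cc(OCc3ccccc3)c2C=C)c2ccc(OC)cc2)Oc2cc(OCc3ccccc3)cc(OCc3ccccc3)c2C=C)cc1 | intermediate
19 | (2S,2'S)-5,5',7-tris(benzyloxy)-7'-methoxy-2,2'-bis(4-methoxyphenyl)-2H,2'H-3,3'-bichromene | COc1ccc([C@@H]2Oc3cc(OCc4ccccc4)cc(OCc4ccccc4)c3C=C2C2=Cc3c(OCc4ccccc4)cc(OC)cc3O[C@H]2c2ccc(OC)cc2)cc1 | intermediate
20 | 4,4'-bis(dihydroboryl) analogue of 21 (BH2 in place of each OH, same arrangement in space, drawn as the monomeric alkylborane) | COc1ccc([C@@H]2Oc3cc(OCc4ccccc4)cc(OCc4ccccc4)c3[C@@H](B)[C@@H]2[C@H]2[C@H](B)c3c(OCc4ccccc4)cc(OC)cc3O[C@H]2c2ccc(OC)cc2)cc1 | intermediate (not isolated)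
21 | (2R,2'R,3S,3'S,4S,4'S)-5,5',7-tris(benzyloxy)-7'-methoxy-2,2'-bis(4-methoxyphenyl)-[3,3'-bichromane]-4,4'-diol | COc1ccc([C@@H]2Oc3cc(OCc4ccccc4)cc(OCc4ccccc4)c3[C@@H](O)[C@@H]2[C@H]2[C@H](O)c3c(OCc4ccccc4)cc(OC)cc3O[C@H]2c2ccc(OC)cc2)cc1 | intermediate
22 | (2R,2'R,3R,3'R)-5,5',7-tris(benzyloxy)-7'-methoxy-2,2'-bis(4-methoxyphenyl)-[3,3'-bichromane]-4,4'-dione | COc1ccc([C@@H]2Oc3cc(OCc4ccccc4)cc(OCc4ccccc4)c3C(=O)[C@@H]2[C@H]2C(=O)c3c(OCc4ccccc4)cc(OC)cc3O[C@H]2c2ccc(OC)cc2)cc1 | intermediate
23 | (2R,2'R,3R,3'R)-5,5',7-trihydroxy-7'-methoxy-2,2'-bis(4-methoxyphenyl)-[3,3'-bichromane]-4,4'-dione | COc1ccc([C@@H]2Oc3cc(O)cc(O)c3C(=O)[C@@H]2[C@H]2C(=O)c3c(O)cc(OC)cc3O[C@H]2c2ccc(OC)cc2)cc1 | target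

## Step count and least certain steps

Total: 16 steps. Longest linear sequence: 12 steps (steps 1, 2 and 7 to 16, from 1). The branch from 10 and 11 (steps 6 to 16) counts 11 steps, and the branch from 5 (steps 3 to 5, then 11 to 16) counts 9 steps.

Step 13 (key step). The most likely failure is stalling after the first ring closure: the disubstituted carbene on C3' is crowded and must reach a 2,6-dioxygenated styrene, so it may be lost to cross metathesis, or the catalyst may rest as an ortho-alkoxy-chelated arylidene. Forcing the reaction thermally would invite oxa-6π opening and reclosure of the 2H-chromene and thus erosion at C2. Fallback, from 18 back to 19: the two ring closures are separated. Under ethylene with the second-generation Hoveyda–Grubbs catalyst RuCl2(=CH-2-iPrOC6H4)(H2IMes), ring-closing enyne metathesis is run so that ethylene intercepts the C3' carbene. This gives the two mono-cyclised trienes, the ring-C-closed triene F1 and the ring-C'-closed triene F2. The mixture, freed from ethylene, is then closed by ordinary ring-closing metathesis between the 1,1-disubstituted alkene and the remaining styrene, which gives 19 from both.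

Step 14. The most likely failure is addition with the wrong regiochemistry: the trioxygenated ring A pushes boron towards C3, as it does when C3 carries only hydrogen, and a C3 borane would then eliminate the ring oxygen. Facial selection governed by the other chromene unit rather than by the adjacent aryl group is the second hazard. Fallback, from 19 back to 22: homogeneous hydrogenation of both ring alkenes with [Ir(cod)(PCy3)(py)]PF6 (syn addition opposite each 2-aryl group; benzyl ethers and the allylic C2–O1 bonds survive) gives the cis,cis-3,3'-biflavan F3. Oxidation at the benzylic positions C4 and C4', which ring A activates, with DDQ in wet CH2Cl2 gives the 4,4'-diol epimer mixture F4, and Dess–Martin oxidation converges on 22.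

Step 7 (step 11 is the same reaction type). The most likely failure is diversion of the alkoxide by the formyl group (hemiacetal formation or hydride transfer from the benzylic–propargylic alkoxide) while substitution on the donor-substituted ring is slow; excess base could also isomerise the propargylic ether. Fallback, from 4 and 12 back to 13: the formyl group is exchanged for a nitrile, a stronger activator that neither accepts hydride nor traps alkoxide. NH2OH·HCl with NaOAc gives the oxime F5, dehydration with Ac2O gives the fluoronitrile F6, SNAr with the sodium alkoxide of 12 gives the aryl ether nitrile F7, and half-reduction with iBu2AlH and aqueous work-up returns 13.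

Step 10. The most likely failure is incomplete conversion and eroded diastereoselectivity, because the elaborate alkyne is the limiting partner, whereas this alkynylation is normally run with the alkyne in excess. Fallback, from 12 back to 18: the order is changed so that the second alkynylation uses a small alkyne in excess. Desilylation of 12 gives the terminal alkynol F8. Zinc–ProPhenol addition of F8 (in excess, with additional Me2Zn for the hydroxyl) to 10 gives the C2-symmetric diol F9, whose enantiomeric purity profits from double stereodifferentiation. SNAr with one equivalent of 4 gives the mono-ether aldehyde F10 (statistical, unreacted F9 being recycled), SNAr with 9 gives the bis-aldehyde F11, and double Wittig methylenation gives 18.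

Step 16. The most likely failure is over-reduction: hydrogenolytic opening of the cyclic benzylic C2–O1 bonds or reduction of the ketones before the last benzyl group is gone. Fallback, from 22 directly to 23: non-reductive debenzylation with BCl3 and pentamethylbenzene as cation scavenger in CH2Cl2 at −78 °C, which spares the non-chelated methyl ethers; no new compound lies on the way.

## Further compounds

F1 | step 13 | (2S)-5,7-bis(benzyloxy)-3-{(3S)-3-[3-(benzyloxy)-5-methoxy-2-vinylphenoxy]-3-(4-methoxyphenyl)prop-1-en-2-yl}-2-(4-methoxyphenyl)-2H-chromene | COc1ccc([C@@H]2Oc3cc(OCc4ccccc4)cc(OCc4ccccc4)c3C=C2C(=C)[C@@H](Oc2cc(OC)cc(OCc3ccccc3)c2C=C)c2ccc(OC)cc2)cc1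
F2 | step 13 | (2S)-5-(benzyloxy)-3-{(3S)-3-[3,5-bis(benzyloxy)-2-vinylphenoxy]-3-(4-methoxyphenyl)prop-1-en-2-yl}-7-methoxy-2-(4-methoxyphenyl)-2H-chromene | COc1ccc([C@H](Oc2cc(OCc3ccccc3)cc(OCc3ccccc3)c2C=C)C(=C)C2=Cc3c(OCc4ccccc4)cc(OC)cc3O[C@H]2c2ccc(OC)cc2)cc1
F3 | step 14 | (2R,2'R,3R,3'R)-5,5',7-tris(benzyloxy)-7'-methoxy-2,2'-bis(4-methoxyphenyl)-3,3'-bichromane | COc1ccc([C@@H]2Oc3cc(OCc4ccccc4)cc(OCc4ccccc4)c3C[C@@H]2[C@H]2Cc3c(OCc4ccccc4)cc(OC)cc3O[C@H]2c2ccc(OC)cc2)cc1
F4 | step 14 | (2R,2'R,3S,3'S)-5,5',7-tris(benzyloxy)-7'-methoxy-2,2'-bis(4-methoxyphenyl)-[3,3'-bichromane]-4,4'-diol, mixture of epimers at C4 and C4' | COc1ccc([C@@H]2Oc3cc(OCc4ccccc4)cc(OCc4ccccc4)c3C(O)[C@@H]2[C@H]2C(O)c3c(OCc4ccccc4)cc(OC)cc3O[C@H]2c2ccc(OC)cc2)cc1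
F5 | step 7 | (E)-2,4-bis(benzyloxy)-6-fluorobenzaldehyde oxime | O/N=C/c1c(F)cc(OCc2ccccc2)cc1OCc1ccccc1
F6 | step 7 | 2,4-bis(benzyloxy)-6-fluorobenzonitrile | N#Cc1c(F)cc(OCc2ccccc2)cc1OCc1ccccc1
F7 | step 7 | 2,4-bis(benzyloxy)-6-{[(1S)-1-(4-methoxyphenyl)-3-(triisopropylsilyl)prop-2-yn-1-yl]oxy}benzonitrile | COc1ccc([C@@H](C#C[Si](C(C)C)(C(C)C)C(C)C)Oc2cc(OCc3ccccc3)cc(OCc3ccccc3)c2C#N)cc1
F8 | step 10 | (R)-1-(4-methoxyphenyl)prop-2-yn-1-ol | COc1ccc([C@@H](C#C)O)cc1
F9 | step 10 | (1S,4S)-1,4-bis(4-methoxyphenyl)but-2-yne-1,4-diol | COc1ccc([C@@H](C#C[C@@H](O)c2ccc(OC)cc2)O)cc1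
F10 | step 10 | 2,4-bis(benzyloxy)-6-{[(1S,4S)-4-hydroxy-1,4-bis(4-methoxyphenyl)but-2-yn-1-yl]oxy}benzaldehyde | COc1ccc([C@@H](C#C[C@@H](O)c2ccc(OC)cc2)Oc2cc(OCc3ccccc3)cc(OCc3ccccc3)c2C=O)cc1
F11 | step 10 | 2-(benzyloxy)-6-{[(1S,4S)-4-[3,5-bis(benzyloxy)-2-formylphenoxy]-1,4-bis(4-methoxyphenyl)but-2-yn-1-yl]oxy}-4-methoxybenzaldehyde | COc1ccc([C@@H](C#C[C@@H](Oc2cc(OC)cc(OCc3ccccc3)c2C=O)c2ccc(OC)cc2)Oc2cc(OCc3ccccc3)cc(OCc3ccccc3)c2C=O)cc1
F0 | step 16 | none | none
A1 | alternative 1 | (E)-4-methoxycinnamic acid | COc1ccc(/C=C/C(=O)O)cc1
A2 | alternative 1 | exo,exo cis-fused 2,6-bis(4-methoxyphenyl)-3,7-dioxabicyclo[3.3.0]octane-4,8-dione, the enantiomer that maps onto 23 | COc1ccc([C@@H]2OC(=O)[C@@H]3[C@H]2C(=O)O[C@H]3c2ccc(OC)cc2)cc1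
A3 | alternative 2 | (2E,3E)-2,3-bis(4-methoxybenzylidene)succinic acid | COc1ccc(/C=C(C(=O)O)\C(C(=O)O)=C/c2ccc(OC)cc2)cc1
A4 | alternative 2 | 3,5-bis(benzyloxy)-2-(trimethylsilyl)phenyl trifluoromethanesulfonate | C[Si](C)(C)c1c(OS(=O)(=O)C(F)(F)F)cc(OCc2ccccc2)cc1OCc1ccccc1
A5 | alternative 2 | (2E,3E)-2,3-bis(4-methoxybenzylidene)-1,4-bis[2-hydroxy-4,6-bis(benzyloxy)phenyl]butane-1,4-dione | COc1ccc(/C=C(C(=O)c2c(O)cc(OCc3ccccc3)cc2OCc2ccccc2)\C(C(=O)c2c(O)cc(OCc3ccccc3)cc2OCc2ccccc2)=C/c2ccc(OC)cc2)cc1
A6 | alternative 3 | 5,7-bis(benzyloxy)-5',7'-dimethoxy-4H,4'H-[3,3'-bichromene]-4,4'-dione | O=c1c(-c2coc3cc(OC)cc(OC)c3c2=O)coc2cc(OCc3ccccc3)cc(OCc3ccccc3)c12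
A7 | alternative 3 | 4-methoxyphenylboronic acid | COc1ccc(B(O)O)cc1
A8 | alternative 3 | (2R,2'R,3R,3'R)-5,7-bis(benzyloxy)-5',7'-dimethoxy-2,2'-bis(4-methoxyphenyl)-[3,3'-bichromane]-4,4'-dione | COc1ccc([C@@H]2Oc3cc(OCc4ccccc4)cc(OCc4ccccc4)c3C(=O)[C@@H]2[C@H]2C(=O)c3c(OC)cc(OC)cc3O[C@H]2c2ccc(OC)cc2)cc1
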